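Lepidine C is achiral. Two 2-benzyl-1H-imidazoles sit on a diaryl ether (ring A is the methoxy-bearing benzene, ring B the meta-substituted one). In each imidazole, C4–C5 is the only ring C–C bond and both carbons carry only H. N1–C2–N3 is an amidine already attached to ArCH2, so each ring can be closed last, at carbon.
Cuts, in order: both N1–H (from N1–PMB); both C4=C5 bonds (C4 from a phosphonate carbon, C5 from an N-formyl carbon); both N1–CHO bonds; both amidine C2–N1 bonds; both amide C2–N3 bonds; finally the ring A C–O bond of the diaryl ether.
Forward: rings A and B are bought and joined first by Ullmann coupling. Both acetic acid arms are then taken side by side in the same flask to amide, amidine and N-formylamidine. Both imidazole rings close in one operation, and acidolysis of the two PMB groups ends the route.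
Stereochemistry: none has to be set; the sp3 centres of the cyclisation adduct disappear on aromatisation.

Key step: step 6

Assumption: C=N geometries in 8, 9 and 10 are left open because amidine-type C=N bonds isomerise readily. Compound 9 is drawn as one of its two tautomers, and 11 is drawn in protonated form as an unassigned mixture of diastereomers.

Step 1
Reactants: 1 methyl (3-hydroxyphenyl)acetate; 2 methyl (2-bromo-5-methoxyphenyl)acetate
Product: 3 methyl {5-methoxy-2-[3-(2-methoxy-2-oxoethyl)phenoxy]phenyl}acetate (diaryl ether diester)
Conditions: CuI (10 mol %), N,N-dimethylglycine·HCl (30 mol %), Cs2CO3 (2.2 equiv), 1,4-dioxane, 100 °C, Ar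
Reagents that add atoms: none
Why: Ligand-accelerated Ullmann diaryl ether coupling, in which the amino acid ligand lets the electron-rich, ortho-substituted bromide 2 react at a temperature the methyl esters tolerate, while ester rather than free acid arms keep a carboxylate from competing as O-nucleophile.

Step 2
Reactants: 3 diaryl ether diester
Product: 4 {2-[3-(carboxymethyl)phenoxy]-5-methoxyphenyl}acetic acid (diacid)
Conditions: LiOH·H2O (5 equiv), THF/MeOH/H2O, rt; then 1 M HCl
Reagents that add atoms: lithium hydroxide (hydroxide oxygen of each CO2H), [Li+].[OH-]
Why: Ordinary saponification of two unhindered methyl esters, to which the aryl ethers are inert.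

Step 3
Reactants: 4 diacid; 5 diethyl (aminomethyl)phosphonate (2.2 equiv)
Product: 6 bis[N-(diethoxyphosphorylmethyl)amide] of diacid 4
Conditions: EDC·HCl (2.4 equiv), HOBt (2.4 equiv), CH2Cl2/DMF, 0 °C to rt
Reagents that add atoms: none
Why: Carbodiimide/HOBt amide coupling of a primary amine with an arylacetic acid, with the phosphonate diester as a spectator.

Step 4
Reactants: 6 bis(phosphonomethyl amide); 7 4-methoxybenzylamine (2.5 equiv)
Product: 9 bis[N-(4-methoxybenzyl)-N'-(diethoxyphosphorylmethyl)amidine] of the diaryl ether diacetic acid, via bis(imidoyl triflate) 8 (not isolated)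
Conditions: Tf2O (2.2 equiv), 2-fluoropyridine (2.4 equiv), CH2Cl2, −78 to 0 °C; then 7, iPr2NEt, 0 °C to rt; aq. K2CO3 work-up
Reagents that add atoms: trifluoromethanesulfonic anhydride, O=S(=O)(OS(=O)(=O)C(F)(F)F)C(F)(F)F (its CF3SO2 group is held only in 8 and is gone in 9)
Why: Electrophilic activation of a secondary amide followed by amine capture is an established amidine synthesis; keeping the electron-poor phosphonomethyl group (not PMB) on the amide nitrogen avoids von Braun-type loss of a benzyl cation from the activated species, and the low temperature keeps the nitrilium carbon from Friedel–Crafts attack on ring B.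

Step 5
Reactants: 9 bis-amidine
Product: 10 bis[N-formyl-N-(4-methoxybenzyl)-N'-(diethoxyphosphorylmethyl)amidine] of the diaryl ether diacetic acid
Conditions: 1H-benzotriazole-1-carbaldehyde (2.6 equiv), iPr2NEt (3 equiv), THF, 0 °C to rt; cold aq. Na2CO3 wash, short plug of neutral Al2O3, used promptly
Reagents that add atoms: 1H-benzotriazole-1-carbaldehyde, O=Cn1nnc2ccccc12
Why: N-acylation of an amidine with an azolide formyl donor; the formyl group should settle on the electron-rich PMB nitrogen and leave C=N on the electron-poor phosphonomethyl nitrogen, because the reversible N-to-N' acyl shift known for N-acylamidines lets the regioisomers equilibrate toward this push–pull arrangement.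

Step 6
Reactants: 10 bis(N-formylamidine) bis-phosphonate
Product: 12 N,N'-bis(4-methoxybenzyl)lepidine C, via bis(oxidophosphonate) adduct 11 (not isolated)
Conditions: KHMDS (2.8 equiv), THF (0.01 M), −78 °C to rt
Reagents that add atoms: none
Why: Proposed new method: KHMDS takes a proton from each P–CH2–N=C unit, the phosphonate-stabilised 2-azaallyl carbanion adds to the formyl carbon held on the other amidine nitrogen to give oxido phosphonate 11, and syn loss of diethyl phosphate through an oxaphosphetane creates C4=C5, so that the phosphonate carbon ends as C4–H and the formyl carbon as C5–H of an aromatic ring. The closest known reaction types are the intramolecular Wittig closure of 2-(acylamino)benzylphosphonium ylides onto the amide carbonyl (indoles), the Madelung cyclisation, which shares the geometry, and intermolecular Horner–Wadsworth–Emmons olefination with anions of N-(phosphonomethyl)imines; closure of an imidazole at C4–C5 in this manner is without precedent. Each of the two rings closes 5-exo-trig at the formyl carbon with the amidine C=N lying inside the new ring, and the arms are too far apart to interfere with each other. The C4 and C5 centres of 11 need no control, since the addition is reversible, C4 epimerises under base and both centres become sp2 on elimination. The step needs C-attack to win over deformylation, and phosphate loss to win over dehydration to a 4-phosphorylimidazole: the five-membered transition state, a hindered silylamide base at low temperature, an imide-like formyl group that lacks N–H, the potassium counter-ion and the gain of aromaticity should secure this. The ArCH2 protons are of similar or higher acidity, but that anion can only close a four-membered ring, so it should return by proton exchange with HN(SiMe3)2 and drain through the productive carbanion, while high dilution holds back formyl transfer between molecules.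

Step 7
Reactants: 12 N,N'-bis(4-methoxybenzyl)lepidine C
Product: 13 lepidine C
Conditions: TFA, anisole (10 equiv), 70 °C, sealed tube; then aq. NaHCO3
Reagents that add atoms: none
Why: Acidolytic N-debenzylation (SN1) in which the protonated imidazole departs from the 4-methoxybenzyl carbon and anisole traps the cation by Friedel–Crafts alkylation, so that electron-rich ring A is not benzylated; the aryl methyl ether and the diaryl ether are inert to TFA.

Compound list
1 | methyl (3-hydroxyphenyl)acetate | COC(=O)Cc1cccc(O)c1 | starting material
2 | methyl (2-bromo-5-methoxyphenyl)acetate | COC(=O)Cc1cc(OC)ccc1Br | starting material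
3 | methyl {5-methoxy-2-[3-(2-methoxy-2-oxoethyl)phenoxy]phenyl}acetate | COC(=O)Cc1cccc(Oc2ccc(OC)cc2CC(=O)OC)c1 | intermediate
4 | {2-[3-(carboxymethyl)phenoxy]-5-methoxyphenyl}acetic acid | OC(=O)Cc1cccc(Oc2ccc(OC)cc2CC(=O)O)c1 | intermediate
5 | diethyl (aminomethyl)phosphonate | CCOP(=O)(CN)OCC | starting material
6 | bis[N-(diethoxyphosphorylmethyl)amide] of 4 | CCOP(=O)(OCC)CNC(=O)Cc1cccc(Oc2ccc(OC)cc2CC(=O)NCP(=O)(OCC)OCC)c1 | intermediate
7 | 4-methoxybenzylamine | COc1ccc(CN)cc1 | starting material
8 | bis(imidoyl triflate) of 6 (formed in the flask) | CCOP(=O)(OCC)CN=C(OS(=O)(=O)C(F)(F)F)Cc1cccc(Oc2ccc(OC)cc2CC(OS(=O)(=O)C(F)(F)F)=NCP(=O)(OCC)OCC)c1 | intermediate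
9 | bis[N-(4-methoxybenzyl)-N'-(diethoxyphosphorylmethyl)amidine] | CCOP(=O)(OCC)CN=C(Cc1cccc(Oc2ccc(OC)cc2CC(=NCP(=O)(OCC)OCC)NCc2ccc(OC)cc2)c1)NCc1ccc(OC)cc1 | intermediate
10 | bis[N-formyl-N-(4-methoxybenzyl)-N'-(diethoxyphosphorylmethyl)amidine] | CCOP(=O)(OCC)CN=C(Cc1cccc(Oc2ccc(OC)cc2CC(=NCP(=O)(OCC)OCC)N(C=O)Cc2ccc(OC)cc2)c1)N(C=O)Cc1ccc(OC)cc1 | intermediate
11 | bis[4-(diethoxyphosphoryl)-5-oxido-1-(4-methoxybenzyl)-4,5-dihydroimidazol-2-ylmethyl] adduct (formed in the flask; drawn protonated; diastereomer mixture) | COc1ccc(Oc2cccc(CC3=NC(P(=O)(OCC)OCC)C(O)N3Cc3ccc(OC)cc3)c2)c(CC2=NC(P(=O)(OCC)OCC)C(O)N2Cc2ccc(OC)cc2)c1 | intermediate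
12 | N,N'-bis(4-methoxybenzyl)lepidine C | COc1ccc(Oc2cccc(Cc3nccn3Cc3ccc(OC)cc3)c2)c(Cc2nccn2Cc2ccc(OC)cc2)c1 | intermediate
13 | lepidine C | COc1ccc(Oc2cccc(Cc3ncc[nH]3)c2)c(Cc2ncc[nH]2)c1 | target

Total step count: 7. Longest linear sequence: 7 steps (from 1 or 2 to 13).

Steps most likely to fail

Step 6 (labelled step). Several things may go wrong:
- The proton may be taken at ArCH2 instead of at P–CH2. The formamide anion could then be expelled, or formyl groups could pass between molecules.
- The base may attack the formyl group.
- The sequence may stall at the oxido phosphonate stage, and this has to be avoided on both arms.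

The fallback uses known chemistry and sets out from diester 3. Condensation with ethylenediamine promoted by AlMe3 in refluxing toluene converts each ester into a 2-imidazoline and gives the bis(2-imidazoline) F1. Dehydrogenation of both rings with PhI(OAc)2 and K2CO3 in DMSO then aromatises them, and the route is rejoined at target 13. In this variant C4–C5 arrives ready-made with the diamine and no protecting group is needed.

Step 5. The formyl group may land on the phosphonomethyl nitrogen or on the benzylic carbon of the ene-diamine tautomer, and it may be lost by hydrolysis during isolation. The fallback forms the amidine C–N bond with the formyl group already in place. It sets out from amine 7 and from amide 6. Amine 7 is heated with ethyl formate to give N-(4-methoxybenzyl)formamide F2. Its sodium salt (NaH, THF) is added at −78 °C to 8, generated from 6 as in step 4. No choice between two nitrogens then arises, and the route is rejoined at 10.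

Step 4. Triflation of the phosphoryl oxygen with loss of ethyl groups may compete. Elimination to a ketenimine or nitrile ylide is possible, and the nitrilium carbon may close onto ring B. The fallback replaces oxygen activation by sulfur activation and sets out from 6. Lawesson's reagent in warm THF thionates only the amide carbonyls to give the bis(thioamide) F3. Methyl iodide in acetonitrile alkylates sulfur to give the bis(S-methyl thioimidate) F4. Displacement of the methylthio groups by amine 7 in THF at rt to 50 °C rejoins the route at 9.

Further compounds
F1 | step 6 | 2-{3-[2-(4,5-dihydro-1H-imidazol-2-ylmethyl)-4-methoxyphenoxy]benzyl}-4,5-dihydro-1H-imidazole (bis-imidazoline) | COc1ccc(Oc2cccc(CC3=NCCN3)c2)c(CC2=NCCN2)c1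
F2 | step 5 | N-(4-methoxybenzyl)formamide | COc1ccc(CNC=O)cc1
F3 | step 4 | bis(thioamide) of 6 | CCOP(=O)(OCC)CNC(=S)Cc1cccc(Oc2ccc(OC)cc2CC(=S)NCP(=O)(OCC)OCC)c1
F4 | step 4 | bis(S-methyl thioimidate) of 6 | CCOP(=O)(OCC)CN=C(SC)Cc1cccc(Oc2ccc(OC)cc2CC(SC)=NCP(=O)(OCC)OCC)c1
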